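# Proposed synthesis of (−)-cubebininolide (16)

## Analysis of the target

The target 16 is a γ-butyrolactone (O1, C1 the carbonyl carbon, C2, C3, C4 the OCH2 carbon) that carries a 3,4,5-trimethoxybenzyl group on C2 and another on C3; the benzylic carbons are called C7' (on C2) and C7'' (on C3). C2 and C3 are the only stereocentres, both R, and the two benzyl groups are trans on the ring. C2 is enolisable, but trans is the more stable arrangement, so a slip at C2 alone tends to correct itself, whereas C3 has no such repair and inversion of both centres would give the enantiomer. Besides the lactone, which hydroxide or alkoxide opens, the sensitive parts are the two very electron-rich arenes and their benzylic C–H bonds, which would not survive ozone or strong electrophilic oxidants. The difficulty is to fix the absolute configuration of two adjacent tertiary carbons that bear only carbon substituents and no heteroatom handle, and to tell C1 (acid level) from C4 (alcohol level) in a molecule that is otherwise C2-symmetric. The strategy rests on the array C7'–C2(C1)–C3(C4)–C7'': it is what is left of a trans-cyclohex-4-ene-1,2-dicarboxylate when the two olefinic carbons are removed, with C2 and C3 as the carboxyl-bearing ring carbons, C1 and C4 as the carboxyl carbons and C7' and C7'' as the allylic ring CH2 groups. Read this way, both stereocentres can come from one Diels–Alder reaction of a fumarate, and the near-symmetry becomes an asset, because a C2-symmetric diol gives the same lactone whichever end is oxidised.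

## Retrosynthetic reasoning

**C7'–aryl and C7''–aryl.** The first cut removes both aryl groups from 16 at the benzylic bonds. The trimethoxyphenyl rings tolerate oxidation least, so they should arrive after every oxidative step, and the two bonds are identical and can be made in one operation. Each arm is traced to a carboxyl-derived radical precursor, which leads to the bis(N-acyloxyphthalimide) 12 and the arylzinc chloride 15. Reagent 15 comes from aryl bromide 13 through the arylmagnesium intermediate 14. In the forward direction a nickel catalyst has to decarboxylate each activated ester to a primary radical at C7' or C7'' and join it to an aryl group from 15, twice in one molecule, without attack on the lactone. Neither radical carbon is a stereocentre.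

**Carboxyl carbons back to an alkene.** Ester 12 is made from diacid 11 with no skeletal change. In 11 the two carboxyl carbons end a six-carbon chain that runs through C7', C2, C3 and C7''. Joining them as a C=C gives the cyclohexene-fused lactone 9. This turns an acyclic stereochemical problem into a cyclohexene that a cycloaddition can deliver. The forward reaction is ozonolysis to dialdehyde 10 and oxidation to 11, under conditions that never open the lactone.

**Oxidation level of C1.** Lactone 9 is taken back to diol 6. Because 6 is C2-symmetric, oxidation of either CH2OH group, through hydroxy aldehyde 7 and lactol 8, leads to the same lactone. No protecting group or differentiating step is needed.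

**Release of the auxiliary.** Diol 6 comes from diester 5 by hydride reduction. The same step removes the chiral ester groups as recoverable 2.

**The (4+2) disconnection.** In 5 the ring bonds that correspond to C2–C7' and C3–C7'' of the target are cut together, giving fumarate 3 and butadiene 4. No other disconnection forms a C–C bond at both stereocentres at once, takes the trans relationship directly from the alkene geometry, and places the absolute control in two ester groups that are removed anyway. The forward reaction needs only facial selectivity on 3.

**The dienophile.** Fumarate 3 is the diester of 1 with two molecules of 2, made by acid-catalysed esterification.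

## Alternatives that were turned down

**Alternative 1:** The lactone ring is the disconnection: C3–C4 and C1–O1 are cut and C7'' is taken back to a ketone.
- Forward key step: keto acid A1 is converted into its carboxylate/ketone enolate, which adds at C3 to formaldehyde A3. The hydroxy acid closes to the 4-aroyl lactone A2, the C3 epimers are meant to drain to trans through the ketone enol, and hydrogenolysis of the C7'' carbonyl would then give 16.
- For it: both arenes come from cheap aromatic carbonyl compounds by classical enolate chemistry, only one stereocentre (C2 of A1) has to come from asymmetric synthesis, no carbon is discarded and there is no twofold cross-coupling. On convergence and atom economy it is stronger than the chosen route.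
- Against it:
  - C3 of A1 carries two acidic hydrogens, so a second hydroxymethylation or dehydration to an α-methylene ketone competes.
  - In A2 the ring oxygen is β to the C7'' ketone, so the enolate needed for the epimerisation can expel the carboxylate (E1cB) and open the lactone.
  - The base that moves C3 can also reach C2, now α to the lactone carbonyl, and inversion at both centres is racemisation.
  - An electron-rich aryl ketone must be reduced to CH2 in the last step.
- Comparison: the chosen route gives up the atom economy, but it sets C2 and C3 together in one stereospecific step and needs no equilibration afterwards.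

**Alternative 2:** Both aromatic rings are taken apart: each trimethoxyphenyl group is traced to a six-membered 1,3-dione, made by conjugate addition of a malonate to an enone and Claisen ring closure.
- Forward key step: the C2-symmetric bis(enone) A4 reacts with two equivalents of dimethyl malonate A6 under NaOMe A7, forming four C–C bonds and two carbocycles in the bis(dione) A5. Its ring stereocentres do not matter, because dealkoxycarbonylation, dehydrogenation to the arene and O-methylation erase them; desilylation and lactonisation would follow.
- For it: it is two-directional, needs no transition metal, uses cheap reagents and would allow other arene substitution patterns. On those points it is stronger.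
- Against it:
  - It rebuilds a ring that can be bought ready-made as 13.
  - A4 already contains both stereocentres, so the key step contributes nothing to the stereochemical problem. The most direct source of that core would be diol 6 of the present route.
  - Several operations are needed to reach A4 from such a diol and about five more after A5.
  - The aromatisation is an oxidation of a polyfunctional intermediate that exists as a mixture of diastereomers and enol tautomers.
- Comparison: the chosen route reaches 16 from 6 in four main-line steps.

**Alternative 3:** This cuts the same C7'–aryl and C7''–aryl bonds as the chosen route but makes them from C–H bonds.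
- Forward key step: in diamide A8 each quinolin-8-yl amide directs palladium to its β-methyl group through a five-membered palladacycle. Twofold arylation by aryl iodide A10 with Pd(OAc)2 A11 and AgOAc A12 gives A9. Removal of both amide groups, reduction to the C2-symmetric diol and oxidative lactonisation would finish.
- For it: it is the most direct construction and nothing is excised. On atom economy and on directness of the aryl–carbon bond formation it is stronger than the chosen route, and the reaction class is established for β-methyl groups.
- Against it:
  - The benzylic CH2 made by the first arylation is still a β-C–H of the same amide and can be arylated again, so clean mono-arylation of two methyl groups at full conversion is a narrow window.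
  - The two bidentate amides sit on adjacent carbons and can hold one palladium between them, which would stall turnover.
  - The stereocentres are α to the amide carbonyls and spend hours with acetate above 100 °C, where epimerisation to the meso diamide threatens.
  - The enantiopure parent diacid of A8 must itself be made or resolved.
  - Cleaving two hindered N-quinolinyl amides needs forcing conditions.
- Comparison: the chosen route loses two carbons by decarboxylation. In return, a radical born from a carboxyl group can be arylated only once and only at the carbon that carried it, the coupling runs at room temperature, and the element of absolute control, 2, is cheap, recoverable and removed by a reduction the route needs anyway.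

Key step: step 2

Remark on the chemistry: the (1S,2R,5S)-menthyl ester is assumed to leave the Re,Re face of the fumarate open and so to give the (1R,2R) adduct; if the facial sense is the opposite one, (−)-menthol replaces 2 and nothing else in the route changes.

## Route

**Step 1**
Reactants: 1 fumaric acid; 2 (+)-menthol, (1S,2R,5S)-5-methyl-2-(propan-2-yl)cyclohexan-1-ol (2.1 equiv)
Product: 3 di-(+)-menthyl fumarate, bis[(1S,2R,5S)-5-methyl-2-(propan-2-yl)cyclohexyl] (2E)-but-2-enedioate
Conditions: TsOH·H2O (cat.), toluene, reflux, Dean–Stark trap
Reagents that add atoms: none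
Why: Fischer esterification driven to completion by azeotropic removal of water; the acyl–oxygen mechanism leaves the menthyl stereocentres untouched and the E alkene, the stable isomer, is kept.

**Step 2**
Reactants: 3 di-(+)-menthyl fumarate; 4 buta-1,3-diene
Product: 5 di-(+)-menthyl (1R,2R)-cyclohex-4-ene-1,2-dicarboxylate
Conditions: Et2AlCl (2 equiv, hexane solution), 4 (excess, condensed in), toluene, −40 to −20 °C; aq. HCl; crystallisation or chromatography
Reagents that add atoms: none
Why: Et2AlCl binds the ester carbonyl oxygens of 3 and lowers its LUMO, so that s-cis butadiene adds in a concerted, suprafacial normal-demand Diels–Alder reaction; the closest known reaction type is the aluminium-Lewis-acid-promoted asymmetric cycloaddition of dimenthyl fumarate with simple 1,3-dienes. The six-membered carbocycle closes by (4+2) cycloaddition, and both new bonds (C2–C7' and C3–C7'' in target numbering) form in the same step. The trans relationship of the two new stereocentres follows from the E geometry of the dienophile, which a suprafacial addition cannot change; with unsubstituted butadiene there is no regiochemical or endo/exo question. The absolute configuration is controlled by the menthyl groups: in the Lewis-acid complex each ester should lie s-trans with the carbinol C–H near the carbonyl plane, which puts the isopropyl group over one face of the alkene, and because 3 is C2-symmetric both auxiliaries cover the same face. The diene is left with the face that is Re at both alkene carbons, and attack there gives the 1R,2R adduct. The only selectivity the step needs is this π-facial one; it is secured by two cooperating auxiliaries, by the low temperature that the Lewis acid makes possible, and by purification of 5 at this stage, where the unwanted 1S,2S isomer is still a diastereomer.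

**Step 3**
Reactants: 5 di-(+)-menthyl (1R,2R)-cyclohex-4-ene-1,2-dicarboxylate
Product: 6 [(1R,2R)-cyclohex-4-ene-1,2-diyl]dimethanol
Conditions: LiAlH4 (excess), THF, 0 °C to reflux; H2O, 15% aq. NaOH, H2O; 2 recovered
Reagents that add atoms: none
Why: Hydride reduction of both hindered esters to primary alcohols; no bond at either stereocentre is made or broken, the trans arrangement is also the stable one, and the auxiliary 2 is set free for reuse.

**Step 4**
Reactants: 6 [(1R,2R)-cyclohex-4-ene-1,2-diyl]dimethanol
Product: 9 (3aR,7aR)-3a,4,7,7a-tetrahydro-2-benzofuran-1(3H)-one, via hydroxy aldehyde 7 (not isolated), via lactol 8 (not isolated)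
Conditions: TEMPO (0.1 equiv), PhI(OAc)2 (2.5 equiv), CH2Cl2, rt
Reagents that add atoms: none
Why: Oxoammonium-mediated oxidative lactonisation of a 1,4-diol: one CH2OH is oxidised to the aldehyde, the neighbouring hydroxyl closes the five-membered lactol, and this is oxidised again. Because 6 is C2-symmetric the two hydroxyls are equivalent and only one lactone can form; the isolated alkene is inert to the oxoammonium salt.

**Step 5**
Reactants: 9 (3aR,7aR)-3a,4,7,7a-tetrahydro-2-benzofuran-1(3H)-one
Product: 11 2,2'-[(3R,4R)-2-oxooxolane-3,4-diyl]diacetic acid, via dialdehyde 10 (not isolated)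
Conditions: O3, CH2Cl2, −78 °C; Me2S, −78 °C to rt; evaporate; NaClO2, NaH2PO4, 2-methylbut-2-ene, t-BuOH/H2O, 0 °C to rt
Reagents that add atoms: ozone, [O-][O+]=O; sodium chlorite, [Na+].[O-]Cl=O
Why: Ozonolysis with reductive quench gives the 1,6-dialdehyde, and Pinnick oxidation takes both formyl groups to carboxylic acids without touching C2 or C3. The conditions stay cold and only weakly acidic so that the lactone is never opened, which matters because in 11 the ring oxygen is γ to the C7'' arm carboxyl carbon as well as to C1 and could close on the wrong one.

**Step 6**
Reactants: 11 2,2'-[(3R,4R)-2-oxooxolane-3,4-diyl]diacetic acid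
Product: 12 bis(1,3-dioxoisoindolin-2-yl) 2,2'-[(3R,4R)-2-oxooxolane-3,4-diyl]diacetate
Conditions: N-hydroxyphthalimide (2.2 equiv), i-PrN=C=N-i-Pr (2.4 equiv), DMAP (0.1 equiv), THF/CH2Cl2, 0 °C to rt
Reagents that add atoms: N-hydroxyphthalimide, O=C1c2ccccc2C(=O)N1O
Why: Carbodiimide (Steglich-type) esterification of the two primary acetic acid arms. If the first activated arm is captured by the second carboxylate, the seven-membered anhydride is opened by N-hydroxyphthalimide and the freed acid is activated again, so the sequence should still converge on the bis(ester).

**Step 7**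
Reactants: 13 5-bromo-1,2,3-trimethoxybenzene
Product: 15 chloro(3,4,5-trimethoxyphenyl)zinc, via arylmagnesium bromide 14 (not isolated)
Conditions: Mg turnings, LiCl, THF, rt; then ZnCl2 (1.0 M in THF), 0 °C to rt; titrate with I2
Reagents that add atoms: zinc dichloride, Cl[Zn]Cl; magnesium, [Mg] (kept only in intermediate 14)
Why: LiCl-assisted magnesium insertion gives the Grignard reagent and transmetalation with ZnCl2 gives the arylzinc chloride, whose low basicity and nucleophilicity let it coexist with the lactone and the activated esters in step 8.

**Step 8**
Reactants: 12 bis(1,3-dioxoisoindolin-2-yl) 2,2'-[(3R,4R)-2-oxooxolane-3,4-diyl]diacetate; 15 chloro(3,4,5-trimethoxyphenyl)zinc (6 equiv)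
Product: 16 (−)-cubebininolide, (3R,4R)-3,4-bis[(3,4,5-trimethoxyphenyl)methyl]oxolan-2-one
Conditions: NiCl2(glyme) (40 mol%), 4,4'-di-tert-butyl-2,2'-bipyridine (80 mol%), THF/DMF, rt; aq. HCl
Reagents that add atoms: none
Why: Nickel-catalysed decarboxylative Negishi-type arylation of redox-active esters, run on both arms: a low-valent aryl–nickel species transfers one electron to each N-acyloxyphthalimide, which loses phthalimide anion and CO2 to give the primary radical at C7' or C7''; capture by aryl–nickel and reductive elimination form the C–aryl bond. The radical carbons are not stereocentres and C3 is untouched. C2 is enolisable but already sits in its preferred trans arrangement and meets only a weakly basic arylzinc at room temperature.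

## Compound list

1 | fumaric acid, (2E)-but-2-enedioic acid | OC(=O)/C=C/C(=O)O | starting material
2 | (+)-menthol, (1S,2R,5S)-5-methyl-2-(propan-2-yl)cyclohexan-1-ol | CC(C)[C@H]1CC[C@H](C)C[C@@H]1O | starting material
3 | di-(+)-menthyl fumarate | CC(C)[C@H]1CC[C@H](C)C[C@@H]1OC(=O)/C=C/C(=O)O[C@H]1C[C@@H](C)CC[C@@H]1C(C)C | intermediate
4 | buta-1,3-diene | C=CC=C | starting material
5 | di-(+)-menthyl (1R,2R)-cyclohex-4-ene-1,2-dicarboxylate | C1[C@H]([C@H](C(=O)O[C@H]2C[C@@H](C)CC[C@@H]2C(C)C)CC=C1)C(=O)O[C@H]1C[C@@H](C)CC[C@@H]1C(C)C | intermediate
6 | [(1R,2R)-cyclohex-4-ene-1,2-diyl]dimethanol | OC[C@@H]1CC=CC[C@H]1CO | intermediate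
7 | (1R,6R)-6-(hydroxymethyl)cyclohex-3-ene-1-carbaldehyde | O=C[C@@H]1CC=CC[C@H]1CO | intermediate
8 | (3aR,7aR)-1,3,3a,4,7,7a-hexahydro-2-benzofuran-1-ol (C1 unassigned) | OC1OC[C@@H]2CC=CC[C@@H]12 | intermediate
9 | (3aR,7aR)-3a,4,7,7a-tetrahydro-2-benzofuran-1(3H)-one | O=C1OC[C@@H]2CC=CC[C@@H]12 | intermediate
10 | 2,2'-[(3R,4R)-2-oxooxolane-3,4-diyl]diacetaldehyde | O=C1OC[C@H](CC=O)[C@H]1CC=O | intermediate
11 | 2,2'-[(3R,4R)-2-oxooxolane-3,4-diyl]diacetic acid | O=C1OC[C@H](CC(=O)O)[C@H]1CC(=O)O | intermediate
12 | bis(1,3-dioxoisoindolin-2-yl) 2,2'-[(3R,4R)-2-oxooxolane-3,4-diyl]diacetate | O=C1OC[C@H](CC(=O)ON2C(=O)c3ccccc3C2=O)[C@H]1CC(=O)ON1C(=O)c2ccccc2C1=O | intermediate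
13 | 5-bromo-1,2,3-trimethoxybenzene | COc1cc(Br)cc(OC)c1OC | starting material
14 | bromo(3,4,5-trimethoxyphenyl)magnesium | COc1cc([Mg]Br)cc(OC)c1OC | intermediate
15 | chloro(3,4,5-trimethoxyphenyl)zinc (THF solution containing LiCl) | COc1cc([Zn]Cl)cc(OC)c1OC | intermediate
16 | (−)-cubebininolide, (3R,4R)-3,4-bis[(3,4,5-trimethoxyphenyl)methyl]oxolan-2-one | COc1cc(C[C@H]2COC(=O)[C@@H]2Cc2cc(OC)c(OC)c(OC)c2)cc(OC)c1OC | target

## Step count and least certain steps

Total step count: 8. Longest linear sequence: 7 steps (1, 2, 3, 4, 5, 6, 8); step 7 is a one-step side branch.

**Step 2 (key step).** Unactivated butadiene adds slowly at the temperature that keeps the two menthyl groups ordered. Warming to force conversion erodes the facial selectivity and lets the Lewis acid oligomerise the diene. The sense of induction is also assumed, not proven here. Fallback, setting out from 3 (with 4) and returning at 5: 3 and 4 are heated without Lewis acid (toluene, sealed vessel, about 140 °C, trace hydroquinone). This thermal cycloaddition should go to completion with little face selectivity and give 5 together with its diastereomer, di-(+)-menthyl (1S,2S)-cyclohex-4-ene-1,2-dicarboxylate F1. The two are separated by fractional crystallisation or chromatography, so the menthyl groups serve as a resolving handle instead of a directing group.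

**Step 8.** The most likely failure is that only one arm couples cleanly. The second primary radical may be reduced by hydrogen abstraction from THF, may dimerise, or may add to the ortho position of the aryl ring already installed on the other arm (six-membered ring closure). The unhindered primary ester carbonyls are also open to direct acyl substitution by the arylzinc. Fallback, setting out from 11 and returning at 16, which also bypasses 12:
- Iododecarboxylation of 11 (PhI(OAc)2, I2, hν, 1,2-dichloroethane, reflux) gives (3R,4R)-3,4-bis(iodomethyl)oxolan-2-one F2.
- Zinc insertion (Zn dust, LiCl, THF) gives the bis(alkylzinc iodide) [(3R,4R)-2-oxooxolane-3,4-diyl]bis(methylene)bis(iodozinc) F3.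
- A two-electron Negishi coupling of F3 with aryl bromide 13 (Pd(OAc)2, SPhos, THF, rt to 50 °C) gives 16. The polarity of the coupling is reversed and no free radical is present when the aryl–carbon bonds form.

**Step 5.** Three processes threaten the yield: intramolecular aldol condensation of the 1,6-dialdehyde before it is oxidised; migration of the lactone acyl group if the ring opens (O1 closing on the C7'' arm carboxyl); and loss of the small, water-soluble diacid during aqueous isolation. Fallback, setting out from 5 and returning at 16, in which the cleavage is done while C1 and C4 are still menthyl esters, so that no lactone or free hydroxyl is present and every intermediate is lipophilic and C2-symmetric: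
- RuCl3 (cat.)/NaIO4 in MeCN/EtOAc/H2O cleaves the alkene of 5 directly to (3R,4R)-3,4-bis(menthyloxycarbonyl)hexanedioic acid F4.
- Esterification as in step 6 gives its bis(1,3-dioxoisoindolin-2-yl) ester F5.
- Arylation with 15 as in step 8 gives di-(+)-menthyl (2R,3R)-2,3-bis(3,4,5-trimethoxybenzyl)butanedioate F6.
- LiAlH4 gives (2R,3R)-2,3-bis(3,4,5-trimethoxybenzyl)butane-1,4-diol F7.
- Ag2CO3 on Celite in refluxing toluene oxidises one of the two equivalent CH2OH groups through the lactol (3R,4R)-3,4-bis(3,4,5-trimethoxybenzyl)oxolan-2-ol F8 to 16.

This fallback also avoids the trans-fused bicycle of step 4.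

**Step 4.** The hydroxy aldehyde may epimerise at the formyl-bearing carbon while it waits to close, which would lead into the cis-fused lactone series. If closure to the trans-fused lactol is slow, over-oxidation of the second hydroxyl can also occur. Fallback, setting out from 6 and returning at 9, which differentiates the two hydroxyls stepwise instead of through a lactol:
- Monosilylation (NaH, 1 equiv; t-BuMe2SiCl, 1 equiv; THF) gives [(1R,6R)-6-({[tert-butyl(dimethyl)silyl]oxy}methyl)cyclohex-3-en-1-yl]methanol F9. It is a single compound because the hydroxyls are equivalent.
- Oxidation with TEMPO (cat.), NaOCl (cat.) and NaClO2 in MeCN/phosphate buffer gives (1R,6R)-6-({[tert-butyl(dimethyl)silyl]oxy}methyl)cyclohex-3-ene-1-carboxylic acid F10. The aldehyde is consumed by chlorite as it forms.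
- Aqueous HF in MeCN removes the silyl group, and the hydroxy acid (1R,6R)-6-(hydroxymethyl)cyclohex-3-ene-1-carboxylic acid F11 lactonises under the same acidic conditions to 9.

## Further compounds

F1 | step 2 | di-(+)-menthyl (1S,2S)-cyclohex-4-ene-1,2-dicarboxylate | C1[C@@H]([C@@H](C(=O)O[C@H]2C[C@@H](C)CC[C@@H]2C(C)C)CC=C1)C(=O)O[C@H]1C[C@@H](C)CC[C@@H]1C(C)C
F2 | step 8 | (3R,4R)-3,4-bis(iodomethyl)oxolan-2-one | O=C1OC[C@H](CI)[C@H]1CI
F3 | step 8 | [(3R,4R)-2-oxooxolane-3,4-diyl]bis(methylene)bis(iodozinc) | O=C1OC[C@H](C[Zn]I)[C@H]1C[Zn]I
F4 | step 5 | (3R,4R)-3,4-bis(menthyloxycarbonyl)hexanedioic acid, menthyl = (1S,2R,5S) | OC(=O)C[C@H]([C@H](C(=O)O[C@H]1C[C@@H](C)CC[C@@H]1C(C)C)CC(=O)O)C(=O)O[C@H]1C[C@@H](C)CC[C@@H]1C(C)C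
F5 | step 5 | bis(1,3-dioxoisoindolin-2-yl) (3R,4R)-3,4-bis(menthyloxycarbonyl)hexanedioate | O=C(C[C@H]([C@H](C(=O)O[C@H]1C[C@@H](C)CC[C@@H]1C(C)C)CC(=O)ON1C(=O)c2ccccc2C1=O)C(=O)O[C@H]1C[C@@H](C)CC[C@@H]1C(C)C)ON1C(=O)c2ccccc2C1=O
F6 | step 5 | di-(+)-menthyl (2R,3R)-2,3-bis(3,4,5-trimethoxybenzyl)butanedioate | COc1cc(C[C@H]([C@H](C(=O)O[C@H]2C[C@@H](C)CC[C@@H]2C(C)C)Cc2cc(OC)c(OC)c(OC)c2)C(=O)O[C@H]2C[C@@H](C)CC[C@@H]2C(C)C)cc(OC)c1OC
F7 | step 5 | (2R,3R)-2,3-bis(3,4,5-trimethoxybenzyl)butane-1,4-diol | COc1cc(C[C@H]([C@H](CO)Cc2cc(OC)c(OC)c(OC)c2)CO)cc(OC)c1OC
F8 | step 5 | (3R,4R)-3,4-bis(3,4,5-trimethoxybenzyl)oxolan-2-ol (C2 unassigned) | COc1cc(C[C@H]2COC(O)[C@@H]2Cc2cc(OC)c(OC)c(OC)c2)cc(OC)c1OC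
F9 | step 4 | [(1R,6R)-6-({[tert-butyl(dimethyl)silyl]oxy}methyl)cyclohex-3-en-1-yl]methanol | OC[C@@H]1CC=CC[C@H]1CO[Si](C)(C)C(C)(C)C
F10 | step 4 | (1R,6R)-6-({[tert-butyl(dimethyl)silyl]oxy}methyl)cyclohex-3-ene-1-carboxylic acid | OC(=O)[C@@H]1CC=CC[C@H]1CO[Si](C)(C)C(C)(C)C
F11 | step 4 | (1R,6R)-6-(hydroxymethyl)cyclohex-3-ene-1-carboxylic acid | OC(=O)[C@@H]1CC=CC[C@H]1CO
A1 | alternative 1 | (2R)-4-oxo-2-(3,4,5-trimethoxybenzyl)-4-(3,4,5-trimethoxyphenyl)butanoic acid | OC(=O)[C@@H](CC(=O)c1cc(OC)c(OC)c(OC)c1)Cc1cc(OC)c(OC)c(OC)c1
A2 | alternative 1 | (3R,4R)-3-(3,4,5-trimethoxybenzyl)-4-(3,4,5-trimethoxybenzoyl)oxolan-2-one | COc1cc(C(=O)[C@H]2COC(=O)[C@@H]2Cc2cc(OC)c(OC)c(OC)c2)cc(OC)c1OC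
A3 | alternative 1 | formaldehyde | C=O
A4 | alternative 2 | (3E,6R,7R,9E)-6,7-bis({[tert-butyl(dimethyl)silyl]oxy}methyl)-1,12-dimethoxydodeca-3,9-diene-2,11-dione | COCC(=O)/C=C/C[C@H]([C@H](CO[Si](C)(C)C(C)(C)C)C/C=C/C(=O)COC)CO[Si](C)(C)C(C)(C)C
A5 | alternative 2 | bis(dione): (2R,3R)-2,3-bis(silyloxymethyl)butane-1,4-diyl core carrying at each end a 2-methoxy-4-(methoxycarbonyl)cyclohexane-1,3-dione ring attached at its C5 (ring centres unassigned) | COC(=O)C1C(C[C@H]([C@H](CO[Si](C)(C)C(C)(C)C)CC2CC(=O)C(OC)C(=O)C2C(=O)OC)CO[Si](C)(C)C(C)(C)C)CC(=O)C(OC)C1=O
A6 | alternative 2 | dimethyl malonate | COC(=O)CC(=O)OC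
A7 | alternative 2 | sodium methoxide | [Na+].[O-]C
A8 | alternative 3 | (2R,3R)-2,3-dimethyl-N1,N4-di(quinolin-8-yl)butanediamide | C[C@H]([C@H](C(=O)Nc1cccc2cccnc12)C)C(=O)Nc1cccc2cccnc12
A9 | alternative 3 | (2R,3R)-N1,N4-di(quinolin-8-yl)-2,3-bis(3,4,5-trimethoxybenzyl)butanediamide | COc1cc(C[C@H]([C@H](C(=O)Nc2cccc3cccnc23)Cc2cc(OC)c(OC)c(OC)c2)C(=O)Nc2cccc3cccnc23)cc(OC)c1OC
A10 | alternative 3 | 5-iodo-1,2,3-trimethoxybenzene | COc1cc(I)cc(OC)c1OC
A11 | alternative 3 | palladium diacetate | CC(=O)[O-].CC(=O)[O-].[Pd+2]
A12 | alternative 3 | silver acetate | CC(=O)[O-].[Ag+]
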